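**Overview**

Retrosynthetic cuts, in order: the bond between ring B and the stilbene CH (Heck); the benzylic C7–O1 bond of dioxane ring C; C9 (CH2OH from an ester); the C7–H bond (carbinol from an aryl ketone); the C8–O4 aryl ether bond (phenoxide plus alpha-bromo keto ester).
Enabling feature: C7 (O1–CH–aryl, para to the free OH of syringyl ring A) and C8 (O4–CH–CH2OH) are the carbonyl carbon and the triply activated alpha carbon of a 3-aryl-2-aryloxy-3-oxopropanoate. C8 is therefore labile before the reduction and C7 after it. O4 is the middle oxygen of the 5-substituted pyrogallol ring B, whose two outer oxygens are equivalent, so ring closure has no regiochemical choice.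
Forward order: rings A, B and D (resorcinol) are bought as arenes. A and B are joined through C8–O4, the ketone and then the ester are reduced, ring C closes at C7–O1, and ring D is attached last through the alkene.
Stereochemistry: C8 comes from the transfer hydrogenation with dynamic kinetic resolution and is not touched again. C7 is set there too, but the reversible closure finally fixes it trans to CH2OH. The E alkene comes from the Heck reaction.

Key step: step 8

Remark on locants: in the running text C7, C8 and C9 are neolignan locants (C7 benzylic, C8 bearing C9H2OH), and O1 and O4 are the ring oxygens on C7 and C8. Locants inside compound names are systematic.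

Assumption: the (R,R)-catalyst is taken to attack the aryl ketone in the usual sense for aryl ketones and with the syn preference known for 2-alkoxy-3-oxo esters, which together give (2R,3S). If the relative sense proved to be anti, the (S,S)-catalyst would supply the same C8 configuration, because C7 is reset in step 10.

**Step 1**
Reactants: 1 acetosyringone
Product: 2 1-[3,5-dimethoxy-4-(methoxymethoxy)phenyl]ethanone
Conditions: MOMCl, i-Pr2NEt, CH2Cl2, 0 °C to rt
Reagents that add atoms: chloromethyl methyl ether (MOMCl), COCCl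
Why: MOM ether formation by O-alkylation of the acidic syringyl phenol with an alpha-chloro ether is fast under amine base and leaves the methyl ketone untouched.

**Step 2**
Reactants: 2 1-[3,5-dimethoxy-4-(methoxymethoxy)phenyl]ethanone
Product: 3 ethyl 3-[3,5-dimethoxy-4-(methoxymethoxy)phenyl]-3-oxopropanoate
Conditions: NaH, (EtO)2CO, THF, reflux; AcOH quench
Reagents that add atoms: diethyl carbonate, CCOC(=O)OCC
Why: the crossed Claisen condensation of the ketone enolate with non-enolisable diethyl carbonate is driven forward by deprotonation of the beta-keto ester formed, as is routine for trialkoxyacetophenones.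

**Step 3**
Reactants: 3 ethyl 3-[3,5-dimethoxy-4-(methoxymethoxy)phenyl]-3-oxopropanoate
Product: 4 ethyl 2-bromo-3-[3,5-dimethoxy-4-(methoxymethoxy)phenyl]-3-oxopropanoate (racemic)
Conditions: NBS (1 equiv), Mg(ClO4)2 (cat.), EtOAc, 0 °C to rt
Reagents that add atoms: N-bromosuccinimide, O=C1CCC(=O)N1Br
Why: Lewis acid-catalysed electrophilic alpha-bromination of the chelated enol of a 1,3-dicarbonyl compound should be much faster than bromination of the acyl-deactivated arene, and the new centre is deliberately racemic.

**Step 4**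
Reactants: 5 4-bromo-2,6-dimethoxybenzaldehyde
Product: 6 4-bromo-2,6-dihydroxybenzaldehyde
Conditions: BBr3, CH2Cl2, −78 °C to rt; H2O
Reagents that add atoms: none
Why: boron tribromide ether cleavage removes both methyl groups, each ortho to the formyl group and so assisted by chelation of boron between the carbonyl and ether oxygens, while the aryl bromide is inert.

**Step 5**
Reactants: 6 4-bromo-2,6-dihydroxybenzaldehyde
Product: 7 4-bromo-2,6-bis(methoxymethoxy)benzaldehyde
Conditions: NaH, MOMCl, DMF, 0 °C to rt
Reagents that add atoms: chloromethyl methyl ether (MOMCl), COCCl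
Why: Williamson-type MOM ether formation from the preformed bis-phenoxide overcomes the hydrogen bonds to the aldehyde that slow amine-base protocols.

**Step 6**
Reactants: 7 4-bromo-2,6-bis(methoxymethoxy)benzaldehyde
Product: 9 4-bromo-2,6-bis(methoxymethoxy)phenol, via aryl formate 8 (not isolated)
Conditions: mCPBA, CH2Cl2, 0 °C to rt; aq NaHCO3 wash; K2CO3 (cat.), MeOH, rt
Reagents that add atoms: 3-chloroperoxybenzoic acid (mCPBA), OOC(=O)c1cccc(Cl)c1
Why: Baeyer–Villiger oxidation of an electron-rich benzaldehyde (the peracid variant of the Dakin oxidation) proceeds with aryl migration because of the two ortho alkoxy groups, and base-catalysed methanolysis of the formate frees the phenol that becomes O4.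

**Step 7**
Reactants: 4 ethyl 2-bromo-3-[3,5-dimethoxy-4-(methoxymethoxy)phenyl]-3-oxopropanoate; 9 4-bromo-2,6-bis(methoxymethoxy)phenol
Product: 10 ethyl 2-[4-bromo-2,6-bis(methoxymethoxy)phenoxy]-3-[3,5-dimethoxy-4-(methoxymethoxy)phenyl]-3-oxopropanoate (racemic)
Conditions: K2CO3, acetone, rt
Reagents that add atoms: none
Why: Williamson-type SN2 displacement of a doubly activated secondary bromide by a phenoxide, the standard entry to 2-aryloxy-3-oxo esters, forms C8–O4 at the only free phenol, and the racemic outcome is what the next step requires.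

**Step 8**
Reactants: 10 ethyl 2-[4-bromo-2,6-bis(methoxymethoxy)phenoxy]-3-[3,5-dimethoxy-4-(methoxymethoxy)phenyl]-3-oxopropanoate (racemic)
Product: 11 ethyl (2R,3S)-2-[4-bromo-2,6-bis(methoxymethoxy)phenoxy]-3-[3,5-dimethoxy-4-(methoxymethoxy)phenyl]-3-hydroxypropanoate (syn)
Conditions: RuCl[(R,R)-TsDPEN](p-cymene) (2 mol %), HCO2H/Et3N (5:2), CH2Cl2, 30 °C; chromatography to remove the anti isomer
Reagents that add atoms: none
Why: this is a Noyori–Ikariya asymmetric transfer hydrogenation run as a dynamic kinetic resolution, a reaction type established for 2-alkoxy- and 2-amido-3-oxo esters, in which Et3N interconverts the two C8 enantiomers of 10 through the enol faster than either is reduced, because C8–H is flanked by ketone, ester and aryloxy groups. The 18-electron hydride RuH[(R,R)-TsDPEN](p-cymene), a divalent ruthenium species, passes Ru–H and N–H to the C=O group in a concerted outer-sphere six-membered transition state, and formic acid regenerates it with loss of CO2. C7 is controlled by the catalyst, since the CH/pi contact between the p-cymene ligand and ring A exposes one ketone face, which with the (R,R)-ligand should give (3S). C8 is controlled by substrate–catalyst matching, since the enantiomer that can hold its aryloxy group away from the incoming hydride reacts much faster, which in the alkoxy series leads to the syn isomer, here (2R). No ring closes in this step. The step needs fast epimerisation, high facial and syn selectivity and chemoselectivity for the ketone, which should be secured by the acidity of C8–H, the aryl ketone motif and the inertness of ester, aryl bromide and MOM ethers to the buffered hydride source; the anti isomer must be removed because it carries the wrong C8 configuration, and step 10 would turn it into the enantiomer of the product.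

**Step 9**
Reactants: 11 ethyl (2R,3S)-2-[4-bromo-2,6-bis(methoxymethoxy)phenoxy]-3-[3,5-dimethoxy-4-(methoxymethoxy)phenyl]-3-hydroxypropanoate
Product: 12 (1S,2S)-2-[4-bromo-2,6-bis(methoxymethoxy)phenoxy]-1-[3,5-dimethoxy-4-(methoxymethoxy)phenyl]propane-1,3-diol
Conditions: LiBH4, THF, 0 °C
Reagents that add atoms: none
Why: chemoselective LiBH4 ester reduction, accelerated by the neighbouring alkoxide and aryloxy oxygen, spares the aryl bromide and MOM ethers and at low temperature should allow neither retro-aldol cleavage nor epimerisation of C8, whose descriptor changes from R to S only because CH2OH ranks below C7.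

**Step 10**
Reactants: 12 (1S,2S)-2-[4-bromo-2,6-bis(methoxymethoxy)phenoxy]-1-[3,5-dimethoxy-4-(methoxymethoxy)phenyl]propane-1,3-diol
Product: 16 (2S,3S)-7-bromo-2-(4-hydroxy-3,5-dimethoxyphenyl)-3-(hydroxymethyl)-2,3-dihydro-1,4-benzodioxin-5-ol, via pentaol 13 (not isolated), via C7 methyl ether 14 (not isolated), via quinone methide 15 (not isolated)
Conditions: HCl (1.25 M in MeOH), 0 °C to rt; evaporate; TsOH·H2O (cat.), THF/toluene, 60 °C
Reagents that add atoms: none
Why: acetal exchange with methanol removes the three MOM groups without releasing free formaldehyde, and acid then ionises the C7 alcohol or methyl ether, para to the free OH of ring A, to the quinone methide or its protonated form, which one of the two equivalent flanking phenols captures in a reversible 6-exo-trig oxa-Michael addition (acid-catalysed benzylic etherification, known for 2-aryloxy-1-arylpropane-1,3-diols), so that C7 settles under thermodynamic control trans to the untouched C8 in the diequatorial half-chair.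

**Step 11**
Reactants: 17 3,5-dihydroxybenzaldehyde
Product: 18 3,5-bis(tert-butyldimethylsilyloxy)benzaldehyde
Conditions: TBSCl, imidazole, DMF, rt
Reagents that add atoms: tert-butyldimethylsilyl chloride, CC(C)(C)[Si](C)(C)Cl
Why: imidazole-promoted silyl ether formation on unhindered phenols is routine and leaves the aldehyde free.

**Step 12**
Reactants: 18 3,5-bis(tert-butyldimethylsilyloxy)benzaldehyde
Product: 19 3,5-bis(tert-butyldimethylsilyloxy)styrene
Conditions: Ph3PCH3Br, KOt-Bu, THF, 0 °C to rt
Reagents that add atoms: methyltriphenylphosphonium bromide, C[P+](c1ccccc1)(c1ccccc1)c1ccccc1.[Br-]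
Why: Wittig methylenation with the non-stabilised ylide converts the aldehyde into the terminal alkene without disturbing the aryl silyl ethers.

**Step 13**
Reactants: 16 (2S,3S)-7-bromo-2-(4-hydroxy-3,5-dimethoxyphenyl)-3-(hydroxymethyl)-2,3-dihydro-1,4-benzodioxin-5-ol
Product: 20 (2S,3S)-7-bromo-5-(tert-butyldimethylsilyloxy)-3-[(tert-butyldimethylsilyloxy)methyl]-2-[4-(tert-butyldimethylsilyloxy)-3,5-dimethoxyphenyl]-2,3-dihydro-1,4-benzodioxine
Conditions: TBSCl (excess), imidazole, DMAP (cat.), DMF, rt to 40 °C
Reagents that add atoms: tert-butyldimethylsilyl chloride, CC(C)(C)[Si](C)(C)Cl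
Why: silyl ether formation masks both phenols and the primary alcohol, which shuts off quinone methide formation at C7 and phenoxide oxidation during the basic, heated coupling.

**Step 14**
Reactants: 19 3,5-bis(tert-butyldimethylsilyloxy)styrene; 20 (2S,3S)-7-bromo-5-(tert-butyldimethylsilyloxy)-3-[(tert-butyldimethylsilyloxy)methyl]-2-[4-(tert-butyldimethylsilyloxy)-3,5-dimethoxyphenyl]-2,3-dihydro-1,4-benzodioxine
Product: 21 (2S,3S)-7-{(E)-2-[3,5-bis(tert-butyldimethylsilyloxy)phenyl]ethenyl}-5-(tert-butyldimethylsilyloxy)-3-[(tert-butyldimethylsilyloxy)methyl]-2-[4-(tert-butyldimethylsilyloxy)-3,5-dimethoxyphenyl]-2,3-dihydro-1,4-benzodioxine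
Conditions: Pd(OAc)2 (5 mol %), P(t-Bu)3·HBF4, Cy2NMe, 1,4-dioxane, 80 °C
Reagents that add atoms: none
Why: in this Mizoroki–Heck reaction, zerovalent palladium carrying the bulky electron-rich phosphine inserts into the unhindered though electron-rich aryl bromide, and syn insertion at the terminal alkene carbon followed by syn beta-hydride elimination should give the E stilbene with both ring stereocentres as spectators.

**Step 15**
Reactants: 21 the penta-TBS ether of step 14
Product: 22 (2S,3S)-7-[(E)-2-(3,5-dihydroxyphenyl)ethenyl]-2-(4-hydroxy-3,5-dimethoxyphenyl)-3-(hydroxymethyl)-2,3-dihydro-1,4-benzodioxin-5-ol (target CNP0319597.1)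
Conditions: TBAF, AcOH, THF, 0 °C to rt, argon
Reagents that add atoms: none
Why: fluoride-induced Si–O cleavage removes all five silyl groups, and the acetic acid buffer and inert gas keep the liberated polyphenol from forming phenoxides that could oxidise or reopen ring C through the quinone methide.

**Compound list**

1 | acetosyringone, 1-(4-hydroxy-3,5-dimethoxyphenyl)ethanone | CC(=O)c1cc(OC)c(O)c(OC)c1 | starting material
2 | 1-[3,5-dimethoxy-4-(methoxymethoxy)phenyl]ethanone | CC(=O)c1cc(OC)c(OCOC)c(OC)c1 | intermediate
3 | ethyl 3-[3,5-dimethoxy-4-(methoxymethoxy)phenyl]-3-oxopropanoate | CCOC(=O)CC(=O)c1cc(OC)c(OCOC)c(OC)c1 | intermediate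
4 | ethyl 2-bromo-3-[3,5-dimethoxy-4-(methoxymethoxy)phenyl]-3-oxopropanoate (racemic) | CCOC(=O)C(Br)C(=O)c1cc(OC)c(OCOC)c(OC)c1 | intermediate
5 | 4-bromo-2,6-dimethoxybenzaldehyde | COc1cc(Br)cc(OC)c1C=O | starting material
6 | 4-bromo-2,6-dihydroxybenzaldehyde | O=Cc1c(O)cc(Br)cc1O | intermediate
7 | 4-bromo-2,6-bis(methoxymethoxy)benzaldehyde | COCOc1cc(Br)cc(OCOC)c1C=O | intermediate
8 | 4-bromo-2,6-bis(methoxymethoxy)phenyl formate (not isolated) | COCOc1cc(Br)cc(OCOC)c1OC=O | intermediate
9 | 4-bromo-2,6-bis(methoxymethoxy)phenol | COCOc1cc(Br)cc(OCOC)c1O | intermediate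
10 | ethyl 2-[4-bromo-2,6-bis(methoxymethoxy)phenoxy]-3-[3,5-dimethoxy-4-(methoxymethoxy)phenyl]-3-oxopropanoate (racemic) | CCOC(=O)C(Oc1c(OCOC)cc(Br)cc1OCOC)C(=O)c1cc(OC)c(OCOC)c(OC)c1 | intermediate
11 | ethyl (2R,3S)-2-[4-bromo-2,6-bis(methoxymethoxy)phenoxy]-3-[3,5-dimethoxy-4-(methoxymethoxy)phenyl]-3-hydroxypropanoate | CCOC(=O)[C@H](Oc1c(OCOC)cc(Br)cc1OCOC)[C@@H](O)c1cc(OC)c(OCOC)c(OC)c1 | intermediate
12 | (1S,2S)-2-[4-bromo-2,6-bis(methoxymethoxy)phenoxy]-1-[3,5-dimethoxy-4-(methoxymethoxy)phenyl]propane-1,3-diol | OC[C@H](Oc1c(OCOC)cc(Br)cc1OCOC)[C@@H](O)c1cc(OC)c(OCOC)c(OC)c1 | intermediate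
13 | (1S,2S)-2-(4-bromo-2,6-dihydroxyphenoxy)-1-(4-hydroxy-3,5-dimethoxyphenyl)propane-1,3-diol (not isolated) | OC[C@H](Oc1c(O)cc(Br)cc1O)[C@@H](O)c1cc(OC)c(O)c(OC)c1 | intermediate
14 | 5-bromo-2-{[(2S)-3-hydroxy-1-(4-hydroxy-3,5-dimethoxyphenyl)-1-methoxypropan-2-yl]oxy}benzene-1,3-diol, both C7 epimers (not isolated) | OC[C@H](Oc1c(O)cc(Br)cc1O)C(OC)c1cc(OC)c(O)c(OC)c1 | intermediate
15 | 4-[(2R)-2-(4-bromo-2,6-dihydroxyphenoxy)-3-hydroxypropylidene]-2,6-dimethoxycyclohexa-2,5-dien-1-one (not isolated) | OC[C@H](Oc1c(O)cc(Br)cc1O)C=C1C=C(OC)C(=O)C(OC)=C1 | intermediate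
16 | (2S,3S)-7-bromo-2-(4-hydroxy-3,5-dimethoxyphenyl)-3-(hydroxymethyl)-2,3-dihydro-1,4-benzodioxin-5-ol (trans) | COc1cc([C@@H]2Oc3cc(Br)cc(O)c3O[C@H]2CO)cc(OC)c1O | intermediate
17 | 3,5-dihydroxybenzaldehyde | O=Cc1cc(O)cc(O)c1 | starting material
18 | 3,5-bis(tert-butyldimethylsilyloxy)benzaldehyde | O=Cc1cc(O[Si](C)(C)C(C)(C)C)cc(O[Si](C)(C)C(C)(C)C)c1 | intermediate
19 | 3,5-bis(tert-butyldimethylsilyloxy)styrene | C=Cc1cc(O[Si](C)(C)C(C)(C)C)cc(O[Si](C)(C)C(C)(C)C)c1 | intermediate
20 | (2S,3S)-7-bromo-5-(tert-butyldimethylsilyloxy)-3-[(tert-butyldimethylsilyloxy)methyl]-2-[4-(tert-butyldimethylsilyloxy)-3,5-dimethoxyphenyl]-2,3-dihydro-1,4-benzodioxine | COc1cc([C@@H]2Oc3cc(Br)cc(O[Si](C)(C)C(C)(C)C)c3O[C@H]2CO[Si](C)(C)C(C)(C)C)cc(OC)c1O[Si](C)(C)C(C)(C)C | intermediate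
21 | (2S,3S)-7-{(E)-2-[3,5-bis(tert-butyldimethylsilyloxy)phenyl]ethenyl}-5-(tert-butyldimethylsilyloxy)-3-[(tert-butyldimethylsilyloxy)methyl]-2-[4-(tert-butyldimethylsilyloxy)-3,5-dimethoxyphenyl]-2,3-dihydro-1,4-benzodioxine | COc1cc([C@@H]2Oc3cc(/C=C/c4cc(O[Si](C)(C)C(C)(C)C)cc(O[Si](C)(C)C(C)(C)C)c4)cc(O[Si](C)(C)C(C)(C)C)c3O[C@H]2CO[Si](C)(C)C(C)(C)C)cc(OC)c1O[Si](C)(C)C(C)(C)C | intermediate
22 | (2S,3S)-7-[(E)-2-(3,5-dihydroxyphenyl)ethenyl]-2-(4-hydroxy-3,5-dimethoxyphenyl)-3-(hydroxymethyl)-2,3-dihydro-1,4-benzodioxin-5-ol | COc1cc([C@@H]2Oc3cc(/C=C/c4cc(O)cc(O)c4)cc(O)c3O[C@H]2CO)cc(OC)c1O | target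

**Step count**

Total step count: 15.
Longest linear sequence: 10 steps (steps 1, 2, 3, 7, 8, 9, 10, 13, 14, 15). The branch from 5 through steps 4, 5 and 6 is equally long.

**Steps most likely to fail**

**1. Step 8.** Reduction of the hindered ketone may be slow. It may also outrun epimerisation at C8, or the bulky 2,6-disubstituted aryloxy group may weaken the syn preference. In each case C8 would not be funnelled cleanly into one configuration.

Fallback, from 9 back to 12: the C7–C8 bond would be formed under auxiliary control instead of the C7–H bond under catalyst control.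
- Phenol 9 would be alkylated with bromoacetic acid (NaH, THF) to give [4-bromo-2,6-bis(methoxymethoxy)phenoxy]acetic acid F1.
- This acid would be coupled with (R)-4-benzyl-1,3-oxazolidin-2-one (PivCl, Et3N, LiCl, THF) to give the N-acyl oxazolidinone F2.
- An Evans syn aldol reaction (Bu2BOTf, Et3N, CH2Cl2, −78 °C) would join F2 to 3,5-dimethoxy-4-(methoxymethoxy)benzaldehyde F3, itself made from syringaldehyde with MOMCl and i-Pr2NEt. It should give the (2R,3S) syn aldol adduct F4.
- LiBH4 in THF would then remove the auxiliary reductively and deliver diol 12.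

**2. Step 10.** The benzylic cation may lose the C8 proton, or lose C9 as formaldehyde. Either process cleaves the aryl ether or erodes C8. The cation may also alkylate the electron-rich rings at carbon, or equilibration to the trans ring may stay incomplete.

Fallback, from 12 back to 16: the quinone methide would be generated as a discrete species without Brønsted acid.
- TMSBr (CH2Cl2, −40 to 0 °C) would cleave the MOM ethers and replace the C7 hydroxyl by bromide.
- Removal of the volatiles and hydrolysis of the transient silyl ethers would leave the benzylic bromide F5 as a mixture of C7 epimers.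
- Shaking its solution with aqueous NaHCO3 would eliminate HBr to give quinone methide 15, which should close to 16 by the same oxa-Michael addition. Mild base would keep the addition reversible, so the trans ring should still be favoured.

**3. Step 7.** The electron-rich, hindered phenoxide may attack bromine instead of carbon, which transfers bromine and returns the parent keto ester. It may also simply deprotonate 4 to an unreactive enolate, so that displacement stalls.

Fallback, from 3 back to 10: C8–O4 would be formed by carbenoid O–H insertion instead of substitution.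
- Regitz diazo transfer (4-acetamidobenzenesulfonyl azide, Et3N, MeCN) onto keto ester 3 would give ethyl 2-diazo-3-[3,5-dimethoxy-4-(methoxymethoxy)phenyl]-3-oxopropanoate F6.
- Its decomposition with Rh2(OAc)4 in the presence of phenol 9 (toluene, 80 °C) should give 10.

**Further compounds**

F1 | step 8 | [4-bromo-2,6-bis(methoxymethoxy)phenoxy]acetic acid | OC(=O)COc1c(OCOC)cc(Br)cc1OCOC
F2 | step 8 | (4R)-4-benzyl-3-{[4-bromo-2,6-bis(methoxymethoxy)phenoxy]acetyl}-1,3-oxazolidin-2-one | O=C(COc1c(OCOC)cc(Br)cc1OCOC)N1[C@H](Cc2ccccc2)COC1=O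
F3 | step 8 | 3,5-dimethoxy-4-(methoxymethoxy)benzaldehyde | COCOc1c(OC)cc(C=O)cc1OC
F4 | step 8 | (4R)-4-benzyl-3-{(2R,3S)-2-[4-bromo-2,6-bis(methoxymethoxy)phenoxy]-3-[3,5-dimethoxy-4-(methoxymethoxy)phenyl]-3-hydroxypropanoyl}-1,3-oxazolidin-2-one | O=C([C@H](Oc1c(OCOC)cc(Br)cc1OCOC)[C@@H](O)c1cc(OC)c(OCOC)c(OC)c1)N1[C@H](Cc2ccccc2)COC1=O
F5 | step 10 | 5-bromo-2-{[(2S)-1-bromo-3-hydroxy-1-(4-hydroxy-3,5-dimethoxyphenyl)propan-2-yl]oxy}benzene-1,3-diol, both C7 epimers | OC[C@H](Oc1c(O)cc(Br)cc1O)C(Br)c1cc(OC)c(O)c(OC)c1
F6 | step 7 | ethyl 2-diazo-3-[3,5-dimethoxy-4-(methoxymethoxy)phenyl]-3-oxopropanoate | CCOC(=O)C(=[N+]=[N-])C(=O)c1cc(OC)c(OCOC)c(OC)c1
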